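Everything rests on building ring C directly on the phenolic oxygen of ring B instead of importing an orsellinic acid. The feature used is the resorcinol pattern of ring C: O2 and O4 are meta, the C4 hydroxyl is para to the ester-bearing C1, and C6 carries the methyl group. Light turns a diazo ketoester into an ester-substituted vinylketene, which joins a silyl ynol ether and aromatizes in one flask, creating C1–C6, C1–C2, C3–C4 and C4–C5. The precursor is the ring A–ring B didepside whose ring B O4 bears a 2-diazo-4-methyl-3-oxopent-4-enoyl group. The ring A hydroxyl is silylated so that no free OH or salicylate chromophore meets the ketene.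

Key step: step 11

Assumption on labels: ring A is the methyl ester terminus, ring B the central methoxy ring and ring C the terminal dihydroxy ring; each ring is numbered from its carboxyl-bearing carbon C1 so that the methyl group sits on C6; the target has no stereocentre.

Step 1
Reactants: 1 methyl orsellinate (methyl 2,4-dihydroxy-6-methylbenzoate)
Product: 2 methyl 4-(benzyloxy)-2-hydroxy-6-methylbenzoate
Conditions: BnBr (1.05 equiv), K2CO3, acetone, reflux
Reagents that add atoms: benzyl bromide, BrCc1ccccc1
Why: Williamson ether synthesis: the C2 hydroxyl is held in a hydrogen bond to the neighbouring ester carbonyl, so a weak base and about one equivalent of halide should alkylate only the more acidic, unhindered C4 hydroxyl.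

Step 2
Reactants: 2 methyl 4-(benzyloxy)-2-hydroxy-6-methylbenzoate
Product: 3 methyl 4-(benzyloxy)-2-methoxy-6-methylbenzoate
Conditions: MeI (3 equiv), K2CO3, DMF, 40 °C
Reagents that add atoms: iodomethane, CI
Why: Williamson ether synthesis on the one hydroxyl left, which in a polar solvent with excess iodomethane should be methylated despite its hydrogen bond, placing the ring B methoxy group of the target.

Step 3
Reactants: 3 methyl 4-(benzyloxy)-2-methoxy-6-methylbenzoate
Product: 5 4-(benzyloxy)-2-methoxy-6-methylbenzoic acid, via potassium carboxylate 4 (not isolated)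
Conditions: KOH, DMSO/H2O, 90 °C; then 1 M HCl, 0 °C
Reagents that add atoms: potassium hydroxide, [K+].[OH-]
Why: Saponification of a di-ortho-substituted benzoate calls for hot concentrated hydroxide in a dipolar solvent, which both ether groups tolerate, and cold acidification should avoid decarboxylation of the electron-rich acid.

Step 4
Reactants: 5 4-(benzyloxy)-2-methoxy-6-methylbenzoic acid; 1 methyl orsellinate
Product: 7 methyl 4-{[4-(benzyloxy)-2-methoxy-6-methylbenzoyl]oxy}-2-hydroxy-6-methylbenzoate, via mixed trifluoroacetic anhydride 6 (not isolated)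
Conditions: (CF3CO)2O, toluene, 0 °C to rt
Reagents that add atoms: none
Why: Mixed-anhydride esterification, the classical depside coupling: the hindered electron-rich acid is activated as 6 and should acylate 1 only at the C4 hydroxyl, because the C2 hydroxyl is deactivated by its hydrogen bond to the ester.

Step 5
Reactants: 7 methyl 4-{[4-(benzyloxy)-2-methoxy-6-methylbenzoyl]oxy}-2-hydroxy-6-methylbenzoate; 8 triisopropylsilyl trifluoromethanesulfonate
Product: 9 methyl 4-{[4-(benzyloxy)-2-methoxy-6-methylbenzoyl]oxy}-6-methyl-2-[(triisopropylsilyl)oxy]benzoate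
Conditions: 2,6-lutidine, CH2Cl2, 0 °C to rt
Reagents that add atoms: none
Why: Silyl ether formation with a silyl triflate and a hindered pyridine base is strong enough for a hydrogen-bonded phenol, and it removes both the only hydroxyl that could later trap an acylketene or a ketene and the salicylate chromophore that would compete for light.

Step 6
Reactants: 9 methyl 4-{[4-(benzyloxy)-2-methoxy-6-methylbenzoyl]oxy}-6-methyl-2-[(triisopropylsilyl)oxy]benzoate
Product: 10 methyl 4-[(4-hydroxy-2-methoxy-6-methylbenzoyl)oxy]-6-methyl-2-[(triisopropylsilyl)oxy]benzoate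
Conditions: H2 (1 atm), 10% Pd/C, EtOAc, rt
Reagents that add atoms: none
Why: Catalytic hydrogenolysis cleaves the benzyl aryl ether under neutral conditions that should leave the aryl ester, the methyl ester and the silyl ether untouched, freeing O4 of ring B as the only hydroxyl.

Step 7
Reactants: 11 Meldrum's acid (2,2-dimethyl-1,3-dioxane-4,6-dione); 12 methacryloyl chloride
Product: 13 5-(1-hydroxy-2-methylprop-2-en-1-ylidene)-2,2-dimethyl-1,3-dioxane-4,6-dione (methacryloyl Meldrum's acid in its enol form)
Conditions: pyridine (2.2 equiv), CH2Cl2, 0 °C to rt; 1 M HCl wash; used crude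
Reagents that add atoms: none
Why: C-acylation of Meldrum's acid through an acylpyridinium species is a standard route to acyl Meldrum's acids, the acid chloride has no alpha hydrogen from which a ketene could form, and the alpha methyl group slows conjugate addition.

Step 8
Reactants: 10 methyl 4-[(4-hydroxy-2-methoxy-6-methylbenzoyl)oxy]-6-methyl-2-[(triisopropylsilyl)oxy]benzoate; 13 methacryloyl Meldrum's acid
Product: 15 methyl 4-({2-methoxy-6-methyl-4-[(4-methyl-3-oxopent-4-enoyl)oxy]benzoyl}oxy)-6-methyl-2-[(triisopropylsilyl)oxy]benzoate, via methacryloylketene 14 (not isolated)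
Conditions: 13 (1.4 equiv), BHT (cat.), toluene, 85 °C
Reagents that add atoms: none
Why: Thermal cycloreversion of an acyl Meldrum's acid releases acetone and CO2 and gives acylketene 14, which the single free phenol of 10 should trap to the aryl beta-keto ester under neutral conditions, a radical inhibitor guarding the enone.

Step 9
Reactants: 15 methyl 4-({2-methoxy-6-methyl-4-[(4-methyl-3-oxopent-4-enoyl)oxy]benzoyl}oxy)-6-methyl-2-[(triisopropylsilyl)oxy]benzoate
Product: 16 methyl 4-({4-[(2-diazo-4-methyl-3-oxopent-4-enoyl)oxy]-2-methoxy-6-methylbenzoyl}oxy)-6-methyl-2-[(triisopropylsilyl)oxy]benzoate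
Conditions: 4-acetamidobenzenesulfonyl azide, Et3N, MeCN, 0 °C to rt, dark
Reagents that add atoms: 4-acetamidobenzenesulfonyl azide, CC(=O)Nc1ccc(cc1)S(=O)(=O)N=[N+]=[N-]
Why: Regitz diazo transfer: the doubly activated methylene is deprotonated by triethylamine and should take up the terminal N2 unit of the sulfonyl azide faster than the enolate can add to the alpha-branched enone or lose aryloxide.

Step 10
Reactants: 17 acetylene; 8 triisopropylsilyl trifluoromethanesulfonate
Product: 20 (triisopropylsilyloxy)ethyne, via lithium acetylide 18 (not isolated), via lithium ethynolate 19 (not isolated)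
Conditions: 17 (excess), n-BuLi, THF, −78 °C; t-BuOOLi (from t-BuOOH and LiN(SiMe3)2, THF, −78 °C), −78 to −10 °C; 8, −78 to 0 °C
Reagents that add atoms: tert-butyl hydroperoxide, CC(C)(C)OO
Why: Oxidation of a lithium acetylide with lithium tert-butyl peroxide transfers one oxygen to the carbanion carbon, and the bulky silyl triflate should then silylate the ynolate on oxygen rather than carbon, which is the standard entry to triisopropylsilyl ynol ethers; excess acetylene and a ceiling of −10 °C hold back disproportionation of the monolithium acetylide.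

Step 11
Reactants: 16 methyl 4-({4-[(2-diazo-4-methyl-3-oxopent-4-enoyl)oxy]-2-methoxy-6-methylbenzoyl}oxy)-6-methyl-2-[(triisopropylsilyl)oxy]benzoate; 20 (triisopropylsilyloxy)ethyne
Product: 25 methyl 4-{[4-({4-hydroxy-6-methyl-2-[(triisopropylsilyl)oxy]benzoyl}oxy)-2-methoxy-6-methylbenzoyl]oxy}-6-methyl-2-[(triisopropylsilyl)oxy]benzoate, via vinylketene 21 (not isolated), via cyclobutenone 22 (not isolated), via dienylketene 23 (not isolated), via cyclohexadienone 24 (not isolated)
Conditions: 20 (3 equiv), 365 nm LED, ClCH2CH2Cl (0.02 M), 20 °C until N2 evolution ends; then dark, 80 °C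
Reagents that add atoms: none
Why: Proposed new method: light absorbed by the diazo dicarbonyl unit, at a wavelength where the silylated depside esters should be nearly transparent and so spared a photo-Fries shift, expels N2 while the isopropenyl carbon moves from the ketone carbonyl to the diazo carbon (Wolff rearrangement, bond C1–C6), carbon migrating ahead of the aryloxy oxygen as is normal for 2-diazo-3-oxo esters, to give vinylketene 21. The CH terminus of 20, made nucleophilic by the silyloxy group, attacks the strongly electrophilic ketene carbonyl carbon and [2+2] addition gives the 3-silyloxy-4-isopropenylcyclobut-2-enone 22 (bonds C3–C4 and C1–C2), so the donor oxygen of 20 decides which alkyne carbon becomes C3 and which C2, while an ester carbonyl is a far weaker heterodiene terminus than a ketone and should leave hetero-[4+2] addition behind. At 80 °C in the dark, 22 opens by reversible conrotatory four-electron cleavage of the former ketene C–C bond to dienylketene 23, and ring C closes by disrotatory six-electron electrocyclization of the ketene carbon onto the terminal CH2 (bond C4–C5); since tautomerization of dienone 24 to the phenol is the only irreversible exit, the unproductive dienylketene geometry and any oxa-closure onto the ester should drain back through 22. The closest known reaction type is the Danheiser benzannulation in its photo-Wolff form, where unsaturated diazo ketones and siloxyalkynes give resorcinol monosilyl ethers, and what is untested is the aryloxycarbonyl group on the ketene alpha carbon. No stereocentre is created in 25, because the racemic quaternary carbon of 22 becomes the planar C1. Chemoselectivity is secured by a substrate without any free hydroxyl, by excess 20 and by the two-stage protocol in which phenol appears only when the ketene source is spent, and even a direct [4+2] use of 21 as a diene would give the 4-O-silyl isomer, which step 12 would carry to the same target.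

Step 12
Reactants: 25 methyl 4-{[4-({4-hydroxy-6-methyl-2-[(triisopropylsilyl)oxy]benzoyl}oxy)-2-methoxy-6-methylbenzoyl]oxy}-6-methyl-2-[(triisopropylsilyl)oxy]benzoate
Product: 26 methyl 4-({4-[(2,4-dihydroxy-6-methylbenzoyl)oxy]-2-methoxy-6-methylbenzoyl}oxy)-2-hydroxy-6-methylbenzoate (target)
Conditions: Bu4NF (2.4 equiv), AcOH (2.4 equiv), THF, 0 °C
Reagents that add atoms: none
Why: Fluoride-induced cleavage of both aryl silyl ethers, driven by the strong Si–F bond, is buffered with acetic acid so that the phenoxides are protonated at once and cannot attack the two depside esters.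

Compound list ("aryl" in 21–24 means the residue of 10 bound through O4 of ring B)
1 | methyl orsellinate (methyl 2,4-dihydroxy-6-methylbenzoate) | COC(=O)c1c(C)cc(O)cc1O | starting material
2 | methyl 4-(benzyloxy)-2-hydroxy-6-methylbenzoate | COC(=O)c1c(C)cc(OCc2ccccc2)cc1O | intermediate
3 | methyl 4-(benzyloxy)-2-methoxy-6-methylbenzoate | COC(=O)c1c(C)cc(OCc2ccccc2)cc1OC | intermediate
4 | potassium 4-(benzyloxy)-2-methoxy-6-methylbenzoate | [K+].[O-]C(=O)c1c(C)cc(OCc2ccccc2)cc1OC | intermediate
5 | 4-(benzyloxy)-2-methoxy-6-methylbenzoic acid | OC(=O)c1c(C)cc(OCc2ccccc2)cc1OC | intermediate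
6 | 4-(benzyloxy)-2-methoxy-6-methylbenzoic trifluoroacetic anhydride | FC(F)(F)C(=O)OC(=O)c1c(C)cc(OCc2ccccc2)cc1OC | intermediate
7 | methyl 4-{[4-(benzyloxy)-2-methoxy-6-methylbenzoyl]oxy}-2-hydroxy-6-methylbenzoate | COC(=O)c1c(C)cc(OC(=O)c2c(C)cc(OCc3ccccc3)cc2OC)cc1O | intermediate
8 | triisopropylsilyl trifluoromethanesulfonate | CC(C)[Si](OS(=O)(=O)C(F)(F)F)(C(C)C)C(C)C | starting material
9 | methyl 4-{[4-(benzyloxy)-2-methoxy-6-methylbenzoyl]oxy}-6-methyl-2-[(triisopropylsilyl)oxy]benzoate | COC(=O)c1c(C)cc(OC(=O)c2c(C)cc(OCc3ccccc3)cc2OC)cc1O[Si](C(C)C)(C(C)C)C(C)C | intermediate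
10 | methyl 4-[(4-hydroxy-2-methoxy-6-methylbenzoyl)oxy]-6-methyl-2-[(triisopropylsilyl)oxy]benzoate | COC(=O)c1c(C)cc(OC(=O)c2c(C)cc(O)cc2OC)cc1O[Si](C(C)C)(C(C)C)C(C)C | intermediate
11 | Meldrum's acid (2,2-dimethyl-1,3-dioxane-4,6-dione) | CC1(C)OC(=O)CC(=O)O1 | starting material
12 | methacryloyl chloride | C=C(C)C(=O)Cl | starting material
13 | 5-(1-hydroxy-2-methylprop-2-en-1-ylidene)-2,2-dimethyl-1,3-dioxane-4,6-dione | C=C(C)C(O)=C1C(=O)OC(C)(C)OC1=O | intermediate
14 | methacryloylketene (4-methylpenta-1,4-diene-1,3-dione) | C=C(C)C(=O)C=C=O | intermediate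
15 | methyl 4-({2-methoxy-6-methyl-4-[(4-methyl-3-oxopent-4-enoyl)oxy]benzoyl}oxy)-6-methyl-2-[(triisopropylsilyl)oxy]benzoate | COC(=O)c1c(C)cc(OC(=O)c2c(C)cc(OC(=O)CC(=O)C(C)=C)cc2OC)cc1O[Si](C(C)C)(C(C)C)C(C)C | intermediate
16 | methyl 4-({4-[(2-diazo-4-methyl-3-oxopent-4-enoyl)oxy]-2-methoxy-6-methylbenzoyl}oxy)-6-methyl-2-[(triisopropylsilyl)oxy]benzoate | COC(=O)c1c(C)cc(OC(=O)c2c(C)cc(OC(=O)C(=[N+]=[N-])C(=O)C(C)=C)cc2OC)cc1O[Si](C(C)C)(C(C)C)C(C)C | intermediate
17 | acetylene | C#C | starting material
18 | lithium acetylide | [Li+].[C-]#C | intermediate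
19 | lithium ethynolate | [Li+].[O-]C#C | intermediate
20 | (triisopropylsilyloxy)ethyne | C#CO[Si](C(C)C)(C(C)C)C(C)C | intermediate
21 | aryl 3-methyl-2-(oxomethylidene)but-3-enoate (ester-substituted vinylketene) | COC(=O)c1c(C)cc(OC(=O)c2c(C)cc(OC(=O)C(=C=O)C(C)=C)cc2OC)cc1O[Si](C(C)C)(C(C)C)C(C)C | intermediate
22 | aryl 2-oxo-1-(prop-1-en-2-yl)-4-[(triisopropylsilyl)oxy]cyclobut-3-ene-1-carboxylate (a 3-silyloxy-4-isopropenylcyclobut-2-enone, racemic at the quaternary carbon) | COC(=O)c1c(C)cc(OC(=O)c2c(C)cc(OC(=O)C3(C(C)=C)C(=O)C=C3O[Si](C(C)C)(C(C)C)C(C)C)cc2OC)cc1O[Si](C(C)C)(C(C)C)C(C)C | intermediate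
23 | aryl (2Z)-5-oxo-2-(prop-1-en-2-yl)-3-[(triisopropylsilyl)oxy]penta-2,4-dienoate (dienylketene, ketenyl group cis to isopropenyl) | COC(=O)c1c(C)cc(OC(=O)c2c(C)cc(OC(=O)/C(C(C)=C)=C(/C=C=O)O[Si](C(C)C)(C(C)C)C(C)C)cc2OC)cc1O[Si](C(C)C)(C(C)C)C(C)C | intermediate
24 | aryl 2-methyl-4-oxo-6-[(triisopropylsilyl)oxy]cyclohexa-1,5-diene-1-carboxylate | COC(=O)c1c(C)cc(OC(=O)c2c(C)cc(OC(=O)C3=C(C)CC(=O)C=C3O[Si](C(C)C)(C(C)C)C(C)C)cc2OC)cc1O[Si](C(C)C)(C(C)C)C(C)C | intermediate
25 | methyl 4-{[4-({4-hydroxy-6-methyl-2-[(triisopropylsilyl)oxy]benzoyl}oxy)-2-methoxy-6-methylbenzoyl]oxy}-6-methyl-2-[(triisopropylsilyl)oxy]benzoate | COC(=O)c1c(C)cc(OC(=O)c2c(C)cc(OC(=O)c3c(C)cc(O)cc3O[Si](C(C)C)(C(C)C)C(C)C)cc2OC)cc1O[Si](C(C)C)(C(C)C)C(C)C | intermediate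
26 | methyl 4-({4-[(2,4-dihydroxy-6-methylbenzoyl)oxy]-2-methoxy-6-methylbenzoyl}oxy)-2-hydroxy-6-methylbenzoate | COC(=O)c1c(C)cc(OC(=O)c2c(C)cc(OC(=O)c3c(C)cc(O)cc3O)cc2OC)cc1O | target

Total step count: 12.
Longest linear sequence: 10 (steps 1–6, 8, 9, 11, 12).

**Steps most likely to fail**

**First, step 11.**
- What may go wrong:
  - the alkyne captures the free carbene before rearrangement;
  - the aryloxy group migrates in place of the isopropenyl group;
  - the ynol ether adds through the ester carbonyl in a hetero-[4+2] sense;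
  - the ketene dimerizes;
  - a light-driven acyl shift occurs in the depside esters.
- The fallback is conventional depside chemistry. It sets out from 10 (with 1 as the source of ring C) and comes back to the route at 26.
- Compound 1 is dibenzylated (BnBr, K2CO3, DMF, 60 °C) to methyl 2,4-bis(benzyloxy)-6-methylbenzoate F1.
- F1 is saponified (KOH, aqueous DMSO, 90 °C, then cold HCl) to 2,4-bis(benzyloxy)-6-methylbenzoic acid F2.
- F2 is condensed with 10 by trifluoroacetic anhydride in toluene, as in step 4, to the ring C dibenzyl ring A silyl tridepside F3.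
- Hydrogenolysis (H2, Pd/C, EtOAc) should give the ring A 2-O-triisopropylsilyl ether of the target F4.
- Buffered Bu4NF, as in step 12, should then give 26.

**Second, step 10.**
- What may go wrong:
  - the monolithium acetylide disproportionates on warming before it is oxidized;
  - the unhindered ynolate is silylated at carbon, leading to a silylketene;
  - the unsubstituted silyl ynol ether isomerizes during isolation.
- The fallback blocks the alkyne terminus. It sets out from 8 and comes back at 20.
- Commercial ethynyltrimethylsilane is lithiated (n-BuLi, THF, −78 °C) and oxidized with t-BuOOLi up to 0 °C, where this acetylide cannot disproportionate.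
- O-silylation with 8 in the same flask gives trimethyl{[(triisopropylsilyl)oxy]ethynyl}silane F5.
- The small carbon-bound silyl group is then removed selectively (K2CO3 cat., MeOH/THF, −20 °C). The bulky oxygen-bound silyl group should be attacked much more slowly, so this should give 20.

**Third, step 8** (together with the supply of 13 in step 7).
- What may go wrong:
  - the enone oligomerizes by a radical or Michael-type path while the acylketene is generated at 85 °C;
  - the beta-keto ester condenses with itself before diazo transfer.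
- The fallback never passes through a free beta-keto ester. It sets out from 10 and comes back at 16.
- Compound 10 is acylated with bromoacetyl bromide (NaHCO3, MeCN, 0 °C) to the ring B O4 bromoacetate F6.
- N,N'-ditosylhydrazine and DBU (THF, 0 °C) should convert F6 into the ring B O4 diazoacetate F7.
- DBU-catalysed aldol-type addition of F7 to methacrolein (MeCN, rt) should give the racemic 2-diazo-3-hydroxy-4-methylpent-4-enoate F8.
- Oxidation of the allylic alcohol with 2-iodoxybenzoic acid (DMSO, rt) should give 16.

Further compounds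
F1 | step 11 | methyl 2,4-bis(benzyloxy)-6-methylbenzoate | COC(=O)c1c(C)cc(OCc2ccccc2)cc1OCc3ccccc3
F2 | step 11 | 2,4-bis(benzyloxy)-6-methylbenzoic acid | OC(=O)c1c(C)cc(OCc2ccccc2)cc1OCc3ccccc3
F3 | step 11 | methyl 4-{[4-({2,4-bis(benzyloxy)-6-methylbenzoyl}oxy)-2-methoxy-6-methylbenzoyl]oxy}-6-methyl-2-[(triisopropylsilyl)oxy]benzoate | COC(=O)c1c(C)cc(OC(=O)c2c(C)cc(OC(=O)c3c(C)cc(OCc4ccccc4)cc3OCc5ccccc5)cc2OC)cc1O[Si](C(C)C)(C(C)C)C(C)C
F4 | step 11 | methyl 4-({4-[(2,4-dihydroxy-6-methylbenzoyl)oxy]-2-methoxy-6-methylbenzoyl}oxy)-6-methyl-2-[(triisopropylsilyl)oxy]benzoate | COC(=O)c1c(C)cc(OC(=O)c2c(C)cc(OC(=O)c3c(C)cc(O)cc3O)cc2OC)cc1O[Si](C(C)C)(C(C)C)C(C)C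
F5 | step 10 | trimethyl{[(triisopropylsilyl)oxy]ethynyl}silane | C[Si](C)(C)C#CO[Si](C(C)C)(C(C)C)C(C)C
F6 | step 8 | methyl 4-({4-[(bromoacetyl)oxy]-2-methoxy-6-methylbenzoyl}oxy)-6-methyl-2-[(triisopropylsilyl)oxy]benzoate | COC(=O)c1c(C)cc(OC(=O)c2c(C)cc(OC(=O)CBr)cc2OC)cc1O[Si](C(C)C)(C(C)C)C(C)C
F7 | step 8 | methyl 4-({4-[(diazoacetyl)oxy]-2-methoxy-6-methylbenzoyl}oxy)-6-methyl-2-[(triisopropylsilyl)oxy]benzoate | COC(=O)c1c(C)cc(OC(=O)c2c(C)cc(OC(=O)C=[N+]=[N-])cc2OC)cc1O[Si](C(C)C)(C(C)C)C(C)C
F8 | step 8 | methyl 4-({4-[(2-diazo-3-hydroxy-4-methylpent-4-enoyl)oxy]-2-methoxy-6-methylbenzoyl}oxy)-6-methyl-2-[(triisopropylsilyl)oxy]benzoate (racemic carbinol) | COC(=O)c1c(C)cc(OC(=O)c2c(C)cc(OC(=O)C(=[N+]=[N-])C(O)C(C)=C)cc2OC)cc1O[Si](C(C)C)(C(C)C)C(C)C
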